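**Plan**
- Last bond made (first cut): the CH2–CH2 bond C3'–C4' of the tetradecyl chain (C1' sits on ring C2). A retro-Kolbe cut gives dodecanoic acid and 4-(1-methyl-4-oxo-1,4-dihydroquinolin-2-yl)butanoic acid; each CO2H is the activating group and leaves as CO2 in the coupling itself.
- Second cut: N1–C2 and C3–C4 of the pyridone ring, back to N-methylisatoic anhydride and the methyl-side enolate of methyl 5-oxohexanoate.
- Forward: the pyridone ring is closed onto the existing benzene ring in one pot, the ester is hydrolysed, and the C11 chain is joined last by anodic mixed decarboxylative radical coupling.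
- Enabling feature: C3' and C4' are unbranched sp3 carbons with no α-heteroatom and no adjacent π-system, three and four atoms from C2 of the N1–C2=C3–C4=O vinylogous-amide ring. Both therefore map onto carboxylic acids, the primary radicals combine instead of ionising, and the quinolone-side radical cannot add to C2=C3 (5-endo at C3, 4-exo at C2).
- Stereochemistry: none to set. Remark on the chemistry: the target has no stereocentre and no stereogenic double bond, so the structure drawn is the only species.

Key step: step 3

Step 1
Reactants: 1 N-methylisatoic anhydride (1-methyl-2H-3,1-benzoxazine-2,4(1H)-dione); 2 methyl 5-oxohexanoate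
Product: 6 methyl 4-(1-methyl-4-oxo-1,4-dihydroquinolin-2-yl)butanoate, via lithium enolate 3 (not isolated), via lithium carbamate 4 (not isolated), via amino diketone 5 (not isolated)
Conditions: 2 (2.2 equiv), LDA (2.2 equiv, commercial solution), THF, −78 °C, 30 min; then 1 (1.0 equiv) in THF, −78 to −40 °C; AcOH (excess), then rt
Reagents that add atoms: none
Why: Acylative quinolone annulation of an isatoic anhydride with a ketone enolate (Coppola-type): the kinetic methyl-side lithium enolate 3 is C-acylated at the activated aroyl carbonyl C4 of the N-carboxyanhydride, the ring-opened carbamate 4 loses CO2 on acidification, and the freed N-methylaniline nitrogen of 5 condenses with the aliphatic ketone (six-membered cyclodehydration) to the aromatic vinylogous amide, while the second equivalent of enolate takes up the acidic diketone proton and the low temperature keeps the δ-keto ester enolate from closing on its own ester.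

Step 2
Reactants: 6 methyl 4-(1-methyl-4-oxo-1,4-dihydroquinolin-2-yl)butanoate
Product: 8 4-(1-methyl-4-oxo-1,4-dihydroquinolin-2-yl)butanoic acid, via lithium carboxylate 7 (not isolated)
Conditions: LiOH·H2O (2 equiv), THF/H2O 3:1, rt; then 1 M HCl to pH 4, filtration or extraction (CH2Cl2/i-PrOH)
Reagents that add atoms: lithium hydroxide, [Li+].[OH-]
Why: Standard ester saponification: hydroxide attacks the unhindered methyl ester, the vinylogous amide of the quinolone is inert to aqueous base at room temperature, and the amphoteric acid should separate near pH 4, between the pKa of the protonated quinolone and that of the carboxylic acid.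

Step 3
Reactants: 8 4-(1-methyl-4-oxo-1,4-dihydroquinolin-2-yl)butanoic acid; 9 dodecanoic acid (lauric acid)
Product: 12 1-methyl-2-tetradecylquinolin-4(1H)-one, via quinolonylpropyl radical 10 (not isolated), via undecyl radical 11 (not isolated)
Conditions: 8 (1 equiv), 9 (8 equiv), KOH (5 mol % of total acid), MeOH, 40–45 °C, undivided cell, Pt anode/Pt cathode, constant current ca. 0.2 A cm−2 until the solution turns slightly basic
Reagents that add atoms: none
Why: Anodic one-electron oxidation of the carboxylates of 8 and 9 at platinum under high current density gives acyloxy radicals that lose CO2 at once, so the primary radicals 10 and 11 arise side by side in the carboxylate layer on the anode and combine to form the C3'–C4' bond. The closest known reaction type is the mixed (crossed) Kolbe electrolysis of a functionalised carboxylic acid with an excess of a fatty acid, a classical way to extend unbranched chains. No ring is closed and no stereocentre is formed, so neither a closure mode nor stereocontrol enters. Three selectivities are needed: cross- over homo-coupling, secured by the eightfold excess of cheap 9, whose own dimer docosane is non-polar and should separate from the polar quinolone on silica; radical coupling over the cationic (Hofer–Moest) path, secured because both radicals are primary and carry no α-heteroatom or α-aryl group; and discharge of carboxylate in preference to oxidation of the N1–C2=C3–C4=O vinylogous amide, favoured by the smooth Pt anode, the weakly acidic medium and the high current density, which keep the anode covered with carboxylate. Radical 10 has no fast intramolecular exit, since attack on ring C3 would be 5-endo-trig and attack on C2 4-exo-trig.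

**Compound list**
1 | N-methylisatoic anhydride (1-methyl-2H-3,1-benzoxazine-2,4(1H)-dione) | CN1C(=O)OC(=O)c2ccccc21 | starting material
2 | methyl 5-oxohexanoate | COC(=O)CCCC(C)=O | starting material
3 | lithium enolate of 2 on the methyl side (methyl 5-(lithiooxy)hex-5-enoate) | [Li]OC(=C)CCCC(=O)OC | intermediate
4 | lithium N-[2-(7-methoxy-3,7-dioxoheptanoyl)phenyl]-N-methylcarbamate | [Li+].[O-]C(=O)N(C)c1ccccc1C(=O)CC(=O)CCCC(=O)OC | intermediate
5 | methyl 7-[2-(methylamino)phenyl]-5,7-dioxoheptanoate | CNc1ccccc1C(=O)CC(=O)CCCC(=O)OC | intermediate
6 | methyl 4-(1-methyl-4-oxo-1,4-dihydroquinolin-2-yl)butanoate | COC(=O)CCCc1cc(=O)c2ccccc2n1C | intermediate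
7 | lithium 4-(1-methyl-4-oxo-1,4-dihydroquinolin-2-yl)butanoate | [Li+].[O-]C(=O)CCCc1cc(=O)c2ccccc2n1C | intermediate
8 | 4-(1-methyl-4-oxo-1,4-dihydroquinolin-2-yl)butanoic acid | OC(=O)CCCc1cc(=O)c2ccccc2n1C | intermediate
9 | dodecanoic acid (lauric acid) | CCCCCCCCCCCC(=O)O | starting material
10 | 3-(1-methyl-4-oxo-1,4-dihydroquinolin-2-yl)propyl radical | [CH2]CCc1cc(=O)c2ccccc2n1C | intermediate
11 | undecyl radical | CCCCCCCCCC[CH2] | intermediate
12 | 1-methyl-2-tetradecylquinolin-4(1H)-one | CCCCCCCCCCCCCCc1cc(=O)c2ccccc2n1C | target

**Count and risks**
Total step count: 3. Longest linear sequence: 3 steps (1 → 6 → 8 → 12).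

Steps most likely to fail, riskiest first:

Step 3. The quinolone ring may be oxidised at the anode in competition with carboxylate discharge, material may be lost to homocoupling, and the hydrocarbon dimer may foul the anode. The fallback sets out from 8 and generates the same radical reductively, so the heterocycle never meets an oxidising potential. Acid 8 would be esterified with N-hydroxyphthalimide (N,N'-diisopropylcarbodiimide, cat. DMAP, CH2Cl2, rt) to the redox-active ester 1,3-dioxoisoindolin-2-yl 4-(1-methyl-4-oxo-1,4-dihydroquinolin-2-yl)butanoate F1. Commercial undecylmagnesium bromide (2 equiv) and ZnCl2 (1 equiv) in THF would give diundecylzinc F2. Nickel-catalysed decarboxylative alkyl–alkyl coupling of F1 with F2 (NiCl2·glyme 20 mol %, 4,4'-di-tert-butyl-2,2'-bipyridine 40 mol %, THF/DMF, rt, aqueous HCl work-up) should form the same C3'–C4' bond and comes back to the route at 12.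

Step 1. The δ-keto ester enolate may close onto its own ester (intramolecular Claisen) before it is acylated, and deprotonation may occur on the methylene side instead of the methyl side. The fallback sets out from 1 and uses a ketone with no internal electrophile, the carboxyl being carried as a terminal alkene. Hex-5-en-2-one (2.2 equiv) and LDA (THF, −78 °C) would give lithium hexa-1,5-dien-2-olate F3. Addition of 1 would lead through lithium N-methyl-N-[2-(3-oxohept-6-enoyl)phenyl]carbamate F4 and, after AcOH, through 1-[2-(methylamino)phenyl]hept-6-ene-1,3-dione F5 to 2-(but-3-en-1-yl)-1-methylquinolin-4(1H)-one F6. Hydroboration with 9-BBN (THF, rt) would give 2-[4-(9-borabicyclo[3.3.1]nonan-9-yl)butyl]-1-methylquinolin-4(1H)-one F7, and NaOH/H2O2 would oxidise it to 2-(4-hydroxybutyl)-1-methylquinolin-4(1H)-one F8. Oxidation with cat. TEMPO and (diacetoxyiodo)benzene (MeCN/H2O, rt) would pass through 4-(1-methyl-4-oxo-1,4-dihydroquinolin-2-yl)butanal F9 and comes back to the route at 8, so that step 2 is not needed.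

Step 2. The amphoteric acid may be recovered incompletely from the aqueous phase at its isoelectric point. The fallback sets out from 6 and avoids water altogether. Cleavage of the methyl ester with potassium trimethylsilanolate (THF, rt) should precipitate potassium 4-(1-methyl-4-oxo-1,4-dihydroquinolin-2-yl)butanoate F10, which would be filtered off and charged directly to the cell of step 3 without added KOH. Proton exchange with the excess of 9 there regenerates 8, where the fallback comes back to the route.

**Further compounds**
F1 | step 3 | 1,3-dioxoisoindolin-2-yl 4-(1-methyl-4-oxo-1,4-dihydroquinolin-2-yl)butanoate | O=C(CCCc1cc(=O)c2ccccc2n1C)ON1C(=O)c2ccccc2C1=O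
F2 | step 3 | diundecylzinc | CCCCCCCCCCC[Zn]CCCCCCCCCCC
F3 | step 1 | lithium hexa-1,5-dien-2-olate | [Li]OC(=C)CCC=C
F4 | step 1 | lithium N-methyl-N-[2-(3-oxohept-6-enoyl)phenyl]carbamate | [Li+].[O-]C(=O)N(C)c1ccccc1C(=O)CC(=O)CCC=C
F5 | step 1 | 1-[2-(methylamino)phenyl]hept-6-ene-1,3-dione | CNc1ccccc1C(=O)CC(=O)CCC=C
F6 | step 1 | 2-(but-3-en-1-yl)-1-methylquinolin-4(1H)-one | C=CCCc1cc(=O)c2ccccc2n1C
F7 | step 1 | 2-[4-(9-borabicyclo[3.3.1]nonan-9-yl)butyl]-1-methylquinolin-4(1H)-one | O=c1cc(CCCCB2C3CCCC2CCC3)n(C)c2ccccc12
F8 | step 1 | 2-(4-hydroxybutyl)-1-methylquinolin-4(1H)-one | OCCCCc1cc(=O)c2ccccc2n1C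
F9 | step 1 | 4-(1-methyl-4-oxo-1,4-dihydroquinolin-2-yl)butanal | O=CCCCc1cc(=O)c2ccccc2n1C
F10 | step 2 | potassium 4-(1-methyl-4-oxo-1,4-dihydroquinolin-2-yl)butanoate | [K+].[O-]C(=O)CCCc1cc(=O)c2ccccc2n1C
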